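**Strategy.** The target is a trans-fused hydroazulene whose oxygenated carbons C5 (epoxide, five-membered ring) and C10 (ester, seven-membered ring) are 1,5-related through C6–C2–C1. Numbering: C1 carries isopropyl, C2/C6 are the fusion atoms, C4 and C8 carry methyl. Everything rests on cutting C2–C6 and C1–C10. One photochemical operation, an intramolecular enol–alkene [2+2] addition followed by hydrogenolytic unmasking and retro-aldol opening of the cyclobutanol, closes the cyclopentanone, expands a cyclopentane into the cycloheptanone and fixes C2. The precursor is the benzyl enol carbonate of a 2-acylcyclopentanone that carries the C8 silyloxy/methyl centre and an (E)-alkene tethered through an (S)-methyl-bearing acyl chain.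

Key step: step 11

Convention: atom labels C1–C10 as above; α is the ring face of the C8 oxygen, β that of the C8 methyl group.
Assumption: the (S,S) antipode of the bisphosphine ligand in step 1 is taken to give the (S)-boronate and hence (R)-4; should the sense of induction be the opposite, the (R,R) ligand is used and nothing else changes.

Step 1
Reactants: 1 3-methylcyclopent-2-en-1-one; 2 bis(pinacolato)diboron
Product: 4 (R)-3-hydroxy-3-methylcyclopentan-1-one, via β-boryl ketone 3 (not isolated)
Conditions: Cu(MeCN)4PF6 (5 mol%), (S,S)-QuinoxP* (6 mol%), LiOt-Bu (10 mol%), DMSO, rt; then NaBO3·4H2O, THF/H2O, rt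
Reagents that add atoms: sodium perborate, [Na+].[Na+].O[B-]1(O)OO[B-](O)(O)OO1
Why: Copper-catalysed enantioselective conjugate borylation, in which the phosphine-bound monovalent copper boryl adds to the β-carbon of the enone on the face chosen by the ligand and so sets the quaternary centre (C8 of the target); perborate oxidation of the C–B bond then proceeds with retention.

Step 2
Reactants: 4 (R)-3-hydroxy-3-methylcyclopentan-1-one
Product: 5 (R)-3-methyl-3-(triethylsilyloxy)cyclopentan-1-one
Conditions: Et3SiOTf, 2,6-lutidine, CH2Cl2, −78 °C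
Reagents that add atoms: triethylsilyl trifluoromethanesulfonate, CC[Si](CC)(CC)OS(=O)(=O)C(F)(F)F
Why: Silylation of the tertiary alcohol with a silyl triflate and a hindered pyridine base at low temperature should outrun enolisation and β-elimination; the silyl group can turn away from the ring, so only an oxygen atom flanks that face, and it comes off later with fluoride without acid or base.

Step 3
Reactants: 6 isobutyraldehyde; 7 triethyl phosphonoacetate
Product: 8 ethyl (E)-4-methylpent-2-enoate
Conditions: NaH, THF, 0 °C → rt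
Reagents that add atoms: none
Why: Horner–Wadsworth–Emmons olefination of an α-branched aldehyde with a stabilised phosphonate anion should give the (E)-enoate.

Step 4
Reactants: 8 ethyl (E)-4-methylpent-2-enoate
Product: 9 (E)-4-methylpent-2-en-1-ol
Conditions: i-Bu2AlH (2.2 equiv), CH2Cl2, −78 → 0 °C; aq. potassium sodium tartrate
Reagents that add atoms: none
Why: The aluminium hydride reduces the conjugated ester by two 1,2-additions to the allylic alcohol and leaves the alkene alone.

Step 5
Reactants: 9 (E)-4-methylpent-2-en-1-ol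
Product: 10 (E)-1-bromo-4-methylpent-2-ene
Conditions: CBr4, PPh3, CH2Cl2, 0 °C
Reagents that add atoms: tetrabromomethane, BrC(Br)(Br)Br
Why: Appel bromination displaces the oxyphosphonium ion of the primary allylic alcohol by SN2 under neutral conditions, so the (E)-geometry should be kept.

Step 6
Reactants: 11 (R)-4-benzyl-3-propionyloxazolidin-2-one; 10 (E)-1-bromo-4-methylpent-2-ene
Product: 12 (R)-4-benzyl-3-[(2S,4E)-2,6-dimethylhept-4-enoyl]oxazolidin-2-one
Conditions: NaN(SiMe3)2, THF, −78 °C; then 10, −78 → −40 °C
Reagents that add atoms: none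
Why: Evans asymmetric alkylation, in which the chelated (Z)-sodium enolate is attacked by the allylic bromide on the face away from the benzyl group of the auxiliary, sets the (S)-methyl centre (C4).

Step 7
Reactants: 12 (R)-4-benzyl-3-[(2S,4E)-2,6-dimethylhept-4-enoyl]oxazolidin-2-one
Product: 14 (2S,4E)-2,6-dimethylhept-4-enoic acid, via peroxy acid 13 (not isolated)
Conditions: LiOH, H2O2, THF/H2O, 0 °C; then aq. Na2SO3; acidify (HCl)
Reagents that add atoms: hydrogen peroxide, OO
Why: Hydroperoxide anion attacks the exocyclic imide carbonyl selectively (auxiliary cleavage) and sulfite reduces the peroxy acid, neither event touching C4.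

Step 8
Reactants: 14 (2S,4E)-2,6-dimethylhept-4-enoic acid
Product: 15 1-[(2S,4E)-2,6-dimethylhept-4-enoyl]-1H-benzotriazole
Conditions: 1H-benzotriazole (4 equiv), SOCl2 (1.05 equiv), CH2Cl2, rt
Reagents that add atoms: 1H-benzotriazole, c1ccc2[nH]nnc2c1
Why: Thionyl chloride with excess benzotriazole converts the acid into a neutral, isolable N-acylbenzotriazole, an acyl donor that favours C-acylation of enolates and is not prone to ketene formation, so C4 should be preserved.

Step 9
Reactants: 5 (R)-3-methyl-3-(triethylsilyloxy)cyclopentan-1-one; 15 1-[(2S,4E)-2,6-dimethylhept-4-enoyl]-1H-benzotriazole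
Product: 16 (4R)-2-[(2S,4E)-2,6-dimethylhept-4-enoyl]-4-methyl-4-(triethylsilyloxy)cyclopentan-1-one (held as its enol)
Conditions: 5 (2.2 equiv), LiN(i-Pr)2 (2.1 equiv), THF, −78 °C; then 15, −78 → −30 °C; aq. NH4Cl
Reagents that add atoms: none
Why: Claisen-type C-acylation of a kinetic lithium enolate: the amide base removes a proton from the CH2 remote from the quaternary β-carbon (which also avoids β-elimination of the silyloxy group), the second enolate equivalent deprotonates the 1,3-diketone as it forms, and no fixed stereocentre arises because the product is enolised.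

Step 10
Reactants: 16 the 1,3-diketone; 17 benzyl chloroformate
Product: 18 benzyl (4R)-2-[(2S,4E)-2,6-dimethylhept-4-enoyl]-4-methyl-4-(triethylsilyloxy)cyclopent-1-en-1-yl carbonate
Conditions: pyridine, CH2Cl2, 0 °C
Reagents that add atoms: none
Why: O-acylation of the diketone enol by the chloroformate should take place at the less hindered ring oxygen, which leaves the ketone next to the branched C4 as the exocyclic carbonyl of the C5(=O)–C6=C10 chromophore.

Step 11
Reactants: 18 the benzyl enol carbonate
Product: 22 trans-fused hydroazulene-5,10-dione (C8 triethylsilyl ether; C1 isopropyl α; C2–H α; C4 methyl β; C6–H β; C8 methyl β), via photoadduct 19 (not isolated), via cyclobutanol 20 (not isolated), via cis-fused diketone 21 (not isolated)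
Conditions: hν (medium-pressure Hg lamp, Pyrex filter, λ > 300 nm), degassed EtOAc (0.005 M), 10 °C; then H2 (1 atm), Pd/C, EtOAc, rt; filter; then DBU (0.2 equiv), rt
Reagents that add atoms: none
Why: The triplet of the β-carbonyloxy enone bonds C6 to C2 through a five-membered transition state (5-exo mode, closing the cyclopentanone) and the 1,4-biradical then collapses at C1–C10 to the cis-fused cyclobutane; hydrogenolysis removes the benzyl carbonate as toluene and CO2, and cyclobutanol 20 breaks the strained C6–C10 bond by retro-aldol onto the C5 ketone, which enlarges the old cyclopentane to the cycloheptanone. The closest known reaction type is the intramolecular de Mayo reaction of 2-acylcycloalkanone enol carbonates. C2 is the only centre that must be set kinetically: the alkene has to add to the cyclopentene face anti to the C8 methyl group (syn to the slimmer silyloxy group), and the (S)-methyl group at C4 should reinforce this, because on that face it sits pseudo-equatorial and cis to C1 in the chair-like five-membered transition state. C1 and C6 are α to the two ketones and are settled thermodynamically by DBU (isopropyl equatorial and trans to C3, trans ring fusion expected), so alkene geometry and the kinetic protonation at C6 do not matter, and C4 is only a control element that is erased later. The step needs straight rather than crossed addition, which the two-atom link between C5 and C2 secures, and facial selectivity, which rests on the matched C4/C8 pair.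

Step 12
Reactants: 22 the silyl-protected dione
Product: 23 C8-hydroxy hydroazulene-5,10-dione
Conditions: HF·pyridine, THF/pyridine, 0 °C → rt
Reagents that add atoms: none
Why: Fluoride cleaves the tertiary silyl ether under mildly acidic, non-basic conditions, so the tertiary β-hydroxy ketone should neither dehydrate nor scramble C8 by retro-aldol/aldol.

Step 13
Reactants: 23 C8-hydroxy hydroazulene-5,10-dione
Product: 24 C8,C10-diol C5-ketone (C10–OH β; anti to C8–OH)
Conditions: Me4NBH(OAc)3, MeCN/AcOH (1:1), −30 → 0 °C
Reagents that add atoms: none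
Why: Evans–Saksena reduction, in which the C8 hydroxyl exchanges onto boron and delivers hydride through a six-membered transition state to the α-face of C10 only (C5 has no β-hydroxyl and this reagent leaves unassisted ketones alone), gives the C10 alcohol anti to the C8 hydroxyl.

Step 14
Reactants: 24 the diol ketone; 25 4-(benzyloxy)benzoyl chloride
Product: 26 C10 4-(benzyloxy)benzoate (C8–OH free; C5 ketone)
Conditions: DMAP (cat.), pyridine, CH2Cl2, 0 °C → rt
Reagents that add atoms: none
Why: DMAP-catalysed acylation esterifies the secondary C10 alcohol, while the tertiary C8 alcohol does not react under these conditions.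

Step 15
Reactants: 26 the hydroxy ester ketone
Product: 27 C8 trimethylsilyl ether of 26
Conditions: N-(trimethylsilyl)imidazole, CH2Cl2, rt
Reagents that add atoms: N-(trimethylsilyl)imidazole, C[Si](C)(C)n1ccnc1
Why: The silylimidazole silylates the tertiary alcohol without enolising the ketone, which keeps an alkoxide away from the ester and from C6–H in the next step.

Step 16
Reactants: 27 the silyl ether ketone
Product: 28 C4=C5 enol triflate (triflate on C5)
Conditions: LiN(i-Pr)2, THF, −78 °C; then PhNTf2, −78 → 0 °C
Reagents that add atoms: N-phenylbis(trifluoromethanesulfonimide), O=S(=O)(N(c1ccccc1)S(=O)(=O)C(F)(F)F)C(F)(F)F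
Why: Kinetic deprotonation by the hindered amide should prefer C4–H (flanked by CH3 and CH2) over the ring-fusion C6–H (flanked by two branched ring carbons and syn to the C8 methyl group), and O-triflation of that enolate places the double bond at C4=C5 while leaving C6 untouched.

Step 17
Reactants: 28 the enol triflate
Product: 30 C4=C5 alkene (C8–OH free; C10 4-(benzyloxy)benzoate), via silyl ether alkene 29 (not isolated)
Conditions: Pd(OAc)2 (5 mol%), PPh3 (10 mol%), n-Bu3N, HCO2H, DMF, 60 °C; then 1 M HCl, THF, rt
Reagents that add atoms: none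
Why: Palladium-catalysed formate reduction of an enol triflate (oxidative addition of zerovalent palladium, formate exchange, loss of CO2, reductive elimination) should give the alkene without double-bond migration, and dilute acid then removes the tertiary trimethylsilyl ether.

Step 18
Reactants: 30 the alkenyl alcohol
Product: 31 4α,5α-epoxide (benzyl ether of the target)
Conditions: VO(acac)2 (5 mol%), t-BuOOH, CH2Cl2, 0 °C → rt
Reagents that add atoms: tert-butyl hydroperoxide, CC(C)(C)OO
Why: Hydroxyl-directed vanadium-catalysed epoxidation, in which the bishomoallylic C8 alkoxide binds the vanadium peroxide and delivers oxygen to the α-face of C4=C5, sets C4 and C5 syn to the C8 hydroxyl; this syn epoxide cannot be opened from the back by that hydroxyl.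

Step 19
Reactants: 31 the benzyl-protected epoxide
Product: 32 CNP0245441.1 (target)
Conditions: H2 (1 atm), Pd/C, EtOAc, rt
Reagents that add atoms: none
Why: Hydrogenolysis of the aryl benzyl ether over palladium frees the phenol under neutral conditions, to which the trialkyl epoxide, the ester and the tertiary alcohol should be inert.

**Compound list**

1 | 3-methylcyclopent-2-en-1-one | CC1=CC(=O)CC1 | starting material
2 | bis(pinacolato)diboron | CC1(C)OB(OC1(C)C)B1OC(C)(C)C(C)(C)O1 | starting material
3 | (S)-3-methyl-3-(4,4,5,5-tetramethyl-1,3,2-dioxaborolan-2-yl)cyclopentan-1-one | O=C1C[C@](C)(B2OC(C)(C)C(C)(C)O2)CC1 | intermediate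
4 | (R)-3-hydroxy-3-methylcyclopentan-1-one | O=C1C[C@](C)(O)CC1 | intermediate
5 | (R)-3-methyl-3-(triethylsilyloxy)cyclopentan-1-one | O=C1C[C@](C)(O[Si](CC)(CC)CC)CC1 | intermediate
6 | isobutyraldehyde | CC(C)C=O | starting material
7 | triethyl phosphonoacetate | CCOC(=O)CP(=O)(OCC)OCC | starting material
8 | ethyl (E)-4-methylpent-2-enoate | CCOC(=O)/C=C/C(C)C | intermediate
9 | (E)-4-methylpent-2-en-1-ol | CC(C)/C=C/CO | intermediate
10 | (E)-1-bromo-4-methylpent-2-ene | CC(C)/C=C/CBr | intermediate
11 | (R)-4-benzyl-3-propionyloxazolidin-2-one | CCC(=O)N1[C@H](Cc2ccccc2)COC1=O | starting material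
12 | (R)-4-benzyl-3-[(2S,4E)-2,6-dimethylhept-4-enoyl]oxazolidin-2-one | CC(C)/C=C/C[C@H](C)C(=O)N1[C@H](Cc2ccccc2)COC1=O | intermediate
13 | (2S,4E)-2,6-dimethylhept-4-eneperoxoic acid | CC(C)/C=C/C[C@H](C)C(=O)OO | intermediate
14 | (2S,4E)-2,6-dimethylhept-4-enoic acid | CC(C)/C=C/C[C@H](C)C(=O)O | intermediate
15 | 1-[(2S,4E)-2,6-dimethylhept-4-enoyl]-1H-benzotriazole | CC(C)/C=C/C[C@H](C)C(=O)n1nnc2ccccc12 | intermediate
16 | (4R)-2-[(2S,4E)-2,6-dimethylhept-4-enoyl]-4-methyl-4-(triethylsilyloxy)cyclopentan-1-one, drawn as its ring enol | CC(C)/C=C/C[C@H](C)C(=O)C1=C(O)C[C@](C)(O[Si](CC)(CC)CC)C1 | intermediate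
17 | benzyl chloroformate | O=C(Cl)OCc1ccccc1 | starting material
18 | benzyl (4R)-2-[(2S,4E)-2,6-dimethylhept-4-enoyl]-4-methyl-4-(triethylsilyloxy)cyclopent-1-en-1-yl carbonate | CC(C)/C=C/C[C@H](C)C(=O)C1=C(OC(=O)OCc2ccccc2)C[C@](C)(O[Si](CC)(CC)CC)C1 | intermediate
19 | photoadduct: cyclopentanone/cyclobutane/cyclopentane tricycle with C2–C6 and C1–C10 formed on the α-face, C10 benzyl carbonate | CC(C)[C@H]1[C@@H]2C[C@H](C)C(=O)[C@@]23C[C@@](C)(O[Si](CC)(CC)CC)C[C@@]13OC(=O)OCc1ccccc1 | intermediate
20 | cyclobutanol: the same tricycle with free C10–OH | CC(C)[C@H]1[C@@H]2C[C@H](C)C(=O)[C@@]23C[C@@](C)(O[Si](CC)(CC)CC)C[C@@]13O | intermediate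
21 | cis-fused C6 epimer of 22 | CC(C)[C@H]1[C@@H]2C[C@H](C)C(=O)[C@@H]2C[C@@](C)(O[Si](CC)(CC)CC)CC1=O | intermediate
22 | trans-fused hydroazulene-5,10-dione, C8 triethylsilyl ether (C1 isopropyl α, C2–H α, C4 methyl β, C6–H β, C8 methyl β) | CC(C)[C@H]1[C@@H]2C[C@H](C)C(=O)[C@H]2C[C@@](C)(O[Si](CC)(CC)CC)CC1=O | intermediate
23 | C8-hydroxy hydroazulene-5,10-dione | CC(C)[C@H]1[C@@H]2C[C@H](C)C(=O)[C@H]2C[C@@](C)(O)CC1=O | intermediate
24 | C8α,C10β-diol C5-ketone | CC(C)[C@H]1[C@@H]2C[C@H](C)C(=O)[C@H]2C[C@@](C)(O)C[C@@H]1O | intermediate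
25 | 4-(benzyloxy)benzoyl chloride | O=C(Cl)c1ccc(OCc2ccccc2)cc1 | starting material
26 | C10 4-(benzyloxy)benzoate with free C8–OH and C5 ketone | CC(C)[C@H]1[C@@H]2C[C@H](C)C(=O)[C@H]2C[C@@](C)(O)C[C@@H]1OC(=O)c1ccc(OCc2ccccc2)cc1 | intermediate
27 | C8 trimethylsilyl ether of 26 | CC(C)[C@H]1[C@@H]2C[C@H](C)C(=O)[C@H]2C[C@@](C)(O[Si](C)(C)C)C[C@@H]1OC(=O)c1ccc(OCc2ccccc2)cc1 | intermediate
28 | C4=C5 enol triflate (triflate on C5) | CC(C)[C@H]1[C@@H]2CC(C)=C(OS(=O)(=O)C(F)(F)F)[C@H]2C[C@@](C)(O[Si](C)(C)C)C[C@@H]1OC(=O)c1ccc(OCc2ccccc2)cc1 | intermediate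
29 | C4=C5 alkene, C8 trimethylsilyl ether | CC(C)[C@H]1[C@@H]2CC(C)=C[C@H]2C[C@@](C)(O[Si](C)(C)C)C[C@@H]1OC(=O)c1ccc(OCc2ccccc2)cc1 | intermediate
30 | C4=C5 alkene, free C8–OH | CC(C)[C@H]1[C@@H]2CC(C)=C[C@H]2C[C@@](C)(O)C[C@@H]1OC(=O)c1ccc(OCc2ccccc2)cc1 | intermediate
31 | 4α,5α-epoxide, O-benzyl ether of the target | CC(C)[C@H]1[C@@H]2C[C@@]3(C)O[C@H]3[C@H]2C[C@@](C)(O)C[C@@H]1OC(=O)c1ccc(OCc2ccccc2)cc1 | intermediate
32 | CNP0245441.1 | CC(C)[C@H]1[C@@H]2C[C@@]3(C)O[C@H]3[C@H]2C[C@@](C)(O)C[C@@H]1OC(=O)c1ccc(O)cc1 | target

Total step count: 19. Longest linear sequence: 17 steps (steps 3–19, from isobutyraldehyde); steps 1–2 form the second branch, which joins at step 9.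

**Steps most likely to fail**

Step 11 – poor facial selectivity in the C6–C2 bond formation, if the C4 methyl group and the C8 substituents steer the tethered alkene to opposite faces of the cyclopentene (mismatched pair). Fallback, from 10 back to 22: the antipodal tether is built in the same way. (S)-4-benzyl-3-propionyloxazolidin-2-one F1 is alkylated with 10 (NaN(SiMe3)2) to the imide F2; LiOH/H2O2 and then Na2SO3 should give, through the peroxy acid F3, the (R)-acid F4; SOCl2/benzotriazole gives the acylbenzotriazole F5; C-acylation of the lithium enolate of 5 gives the diketone F6, and benzyl chloroformate/pyridine the enol carbonate F7. Irradiation and hydrogenolysis as in step 11 should lead through the photoadduct F8 and the cyclobutanol F9 to the C4-epimeric diketone F10, and the DBU treatment, which also equilibrates C4 (α to the C5 ketone), converges on 22.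

Step 16 – loss of regiocontrol in the enolisation through competing deprotonation at the ring-fusion C6–H, which would place the double bond at C5=C6 and erode the C6 configuration. Fallback, from 27 back to 29: regiochemistry is taken from a stereospecific elimination instead of a kinetic enolate. NaBH4 (THF/MeOH, −20 °C) reduces the C5 ketone of 27; because C4–H is α and C6–H is β, either carbinol epimer can lose only the C4 hydrogen when the matching elimination mode is chosen. The β-alcohol F11 is converted (MsCl, Et3N) into the mesylate F12 and eliminated anti with DBU in hot toluene, whereas the α-alcohol F13 is eliminated syn with the Burgess reagent in warm toluene; both should give 29.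

Step 18 – poor facial selectivity of oxygen transfer, if the remote C8 hydroxyl does not hold the oxidant over the α-face. Fallback, from 30 back to 31: reagent control replaces substrate direction. Shi epoxidation of the trisubstituted alkene with the fructose-derived chiral ketone (the antipode matched to the α-face), KHSO5 as oxidant, in K2CO3-buffered MeCN/dimethoxymethane/H2O at 0 °C should give 31 directly; no new compound is made.

**Further compounds**

F1 | step 11 | (S)-4-benzyl-3-propionyloxazolidin-2-one | CCC(=O)N1[C@@H](Cc2ccccc2)COC1=O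
F2 | step 11 | (S)-4-benzyl-3-[(2R,4E)-2,6-dimethylhept-4-enoyl]oxazolidin-2-one | CC(C)/C=C/C[C@@H](C)C(=O)N1[C@@H](Cc2ccccc2)COC1=O
F3 | step 11 | (2R,4E)-2,6-dimethylhept-4-eneperoxoic acid | CC(C)/C=C/C[C@@H](C)C(=O)OO
F4 | step 11 | (2R,4E)-2,6-dimethylhept-4-enoic acid | CC(C)/C=C/C[C@@H](C)C(=O)O
F5 | step 11 | 1-[(2R,4E)-2,6-dimethylhept-4-enoyl]-1H-benzotriazole | CC(C)/C=C/C[C@@H](C)C(=O)n1nnc2ccccc12
F6 | step 11 | (4R)-2-[(2R,4E)-2,6-dimethylhept-4-enoyl]-4-methyl-4-(triethylsilyloxy)cyclopentan-1-one, drawn as its ring enol | CC(C)/C=C/C[C@@H](C)C(=O)C1=C(O)C[C@](C)(O[Si](CC)(CC)CC)C1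
F7 | step 11 | benzyl (4R)-2-[(2R,4E)-2,6-dimethylhept-4-enoyl]-4-methyl-4-(triethylsilyloxy)cyclopent-1-en-1-yl carbonate | CC(C)/C=C/C[C@@H](C)C(=O)C1=C(OC(=O)OCc2ccccc2)C[C@](C)(O[Si](CC)(CC)CC)C1
F8 | step 11 | C4 epimer of photoadduct 19 | CC(C)[C@H]1[C@@H]2C[C@@H](C)C(=O)[C@@]23C[C@@](C)(O[Si](CC)(CC)CC)C[C@@]13OC(=O)OCc1ccccc1
F9 | step 11 | C4 epimer of cyclobutanol 20 | CC(C)[C@H]1[C@@H]2C[C@@H](C)C(=O)[C@@]23C[C@@](C)(O[Si](CC)(CC)CC)C[C@@]13O
F10 | step 11 | C4 epimer of dione 22 (C4 methyl α) | CC(C)[C@H]1[C@@H]2C[C@@H](C)C(=O)[C@H]2C[C@@](C)(O[Si](CC)(CC)CC)CC1=O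
F11 | step 16 | C5 β-alcohol from 27 | CC(C)[C@H]1[C@@H]2C[C@H](C)[C@H](O)[C@H]2C[C@@](C)(O[Si](C)(C)C)C[C@@H]1OC(=O)c1ccc(OCc2ccccc2)cc1
F12 | step 16 | C5 β-methanesulfonate of F11 | CC(C)[C@H]1[C@@H]2C[C@H](C)[C@H](OS(C)(=O)=O)[C@H]2C[C@@](C)(O[Si](C)(C)C)C[C@@H]1OC(=O)c1ccc(OCc2ccccc2)cc1
F13 | step 16 | C5 α-alcohol from 27 | CC(C)[C@H]1[C@@H]2C[C@H](C)[C@@H](O)[C@H]2C[C@@](C)(O[Si](C)(C)C)C[C@@H]1OC(=O)c1ccc(OCc2ccccc2)cc1
F0 | step 18 | none | none
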